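**Assumptions and corrections (remarks on the chemistry)**

- Ring labels: A is the terminal 2,4,6-trioxygenated ring, followed by B, C, D and E (the terminal 3,4,5-trioxygenated ring). In each ring C1 is the carbon bonded to the ether oxygen on the ring A side (in ring A, the carbon bonded to its only ether oxygen). The second ether oxygen sits at C4 in ring B, C6 in ring C and C5 in ring D.
- Structures 12, 14 and 15 were compared atom by atom and agree with each other; no skeleton needed correction. There are no stereocentres anywhere in the route.
- A peracid acting on the methyl ethers is mechanistically a Baeyer–Villiger oxidation with a Dakin-type outcome. Its first product is the tris(aryl formate) 13, which is cleaved in the same operation to reach 14.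
- The AB phenol 11 is made with the same fluoride displacement and oxygen insertion used for rings C to E, starting from 2,4,6-trimethoxyphenol 8 (assumed commercial). This replaces a copper-mediated arylation of an oxidation-prone hydroquinone by a doubly ortho-substituted, electron-rich aryl bromide.
- The extra oxygen needed on the ring C unit cannot come from demethylation. It is introduced at C3 of the fluoroaldehyde by bromination, borylation and N-oxide oxidation.

## Structural features

The target is a linear pentamer of benzene rings A to E joined only by four diaryl ether oxygens. It carries thirteen free phenolic hydroxyls and has no stereocentre and no stereogenic axis, so no stereocentres stand next to each other. Ring A is a 2,4,6-trihydroxyphenyl group, ring B a 1,4-dioxygenated ring with hydroxyls at C3 and C5, and ring E a 3,4,5-trihydroxyphenyl group. Ring C is pentaoxygenated, with ether oxygens on the adjacent carbons C1 (to ring B) and C6 (to ring D) and hydroxyls at C3, C4 and C5. Ring D has ether oxygens at C1 and C5 and hydroxyls at C3 and C4. The free polyphenol, with its pyrogallol-type arrays, is sensitive to air oxidation, above all in base, so all hydroxyls stay masked until the last step. The real difficulty is placing seventeen oxygens correctly on five rings and making the two crowded ether bonds at ring C on rings too electron-rich for direct nucleophilic aromatic substitution. The key step exploits the C4 hydroxyl of rings C, D and E, which lies para to C1 and between two oxygenated carbons. A formyl group at C4 first activates a fluoride at C1 for displacement and is then converted into that hydroxyl by aryl migration from carbon to oxygen.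

## Logic of the disconnections

**15 to 14.** Ten O–CH3 bonds are cut. Methyl ethers are the smallest masks that survive carbonate in hot dipolar solvents and peracid, and they keep every intermediate stable to air. The forward step must cleave ten aryl methyl ethers without touching four diaryl ether bonds and must deliver the polyphenol without oxidation.

**14 to 12 (through 13).** The three C4–O bonds of rings C, D and E are traced back to C4–CHO bonds. This turns three oxygens that are hard to differentiate into three identical formyl groups, each of which is the activator needed for ether formation one stage earlier. The forward step requires aryl rather than hydride migration at all three sites, and the liberated phenols must not meet the oxidant.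

**12 to 11 and 7.** The bond between C1 of ring C and the ether oxygen of ring B is cut. This is the most crowded ether and is placed last among the couplings so that both partners are fully elaborated and the union is convergent (2 + 3 rings). The forward step needs a doubly ortho-substituted phenoxide to displace a fluoride that has an aryloxy neighbour, faster than it attacks the other formyl-activated ether carbons.

**7 to 6 and 3.** The bond between C1 of ring D and the oxygen on C6 of ring C is cut. The electrophile 3 has an unhindered fluoride para to a formyl group. The nucleophile 6 carries its own fluoride, which must stay silent while its neighbouring oxygen is anionic and become reactive only afterwards.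

**3 to 2 and 1.** The bond between C1 of ring E and the oxygen on C5 of ring D is cut, giving two monocyclic aldehydes. The forward step needs the fluoride of 1 to react in preference to the newly activated fluoride of the product, which is handled by an excess of 1.

**2 to 1.** One O–CH3 bond ortho to the formyl group is cut. The forward step needs mono-selective, chelation-controlled ether cleavage.

**6 to 4 to 1.** The C3–O bond of the ring C unit is cut back to a C3–B bond (5) and then a C3–Br bond (4), and finally to the C3–H bond of 1. All directing groups of 1 converge on C3, so the halogenation is unambiguous. The forward oxidation must spare the formyl group.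

**11 to 9 to 8 and 1.** The C4–O bond of ring B is traced back to a C4–CHO bond (through 10), and the bond between C1 of ring B and the ring A oxygen is cut. The whole synthesis then rests on two starting materials, 1 (used four times) and 8. The forward steps are the same displacement and oxygen insertion as above, so this branch also rehearses the key step on a small scale.

## Other disconnections considered

**Alternative 1:** Ring A is opened at one C–C bond, between a hydroxyl-bearing carbon and the neighbouring CH. This leads to the acyclic triketide A2, a methyl 4-aryloxy-3,5-dioxohexanoate whose aryl group is the ring B to E tetramer; A2 would come from O-alkylation of the tetramer phenol A3. In the forward key step an excess of strong base would form the polyanion of A2, the terminal methyl carbanion would attack the ester carbon in an intramolecular Claisen condensation, and the cyclic triketone would enolise to A1, which has a free ring A triol.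
- In its favour: it follows the polyketide logic by which phloroglucinol rings arise, delivers ring A without protecting groups, and forms the A–O–B bond at an sp3 carbon.
- Against it: acyclic 3,5-diketo esters tend to close through the enol oxygen to a pyranone rather than through carbon. The carbon that must attack is the least acidic site, and the ester sits next to an enolate that deactivates it. The 2-aryloxy-1,3-diketone unit is open to retro-Claisen cleavage. A3 still contains rings C, D and E with every oxygen and both crowded ethers, so the hard part is only postponed.
- Comparison on structure: the alternative addresses ring A, which costs the chosen plan one displacement with purchased 8, and leaves the C4 oxygens of rings C to E unexplained.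
- Comparison on mechanism: a carbanion cyclisation with a competing O-acylation is less biased than an aryl migration assisted by three oxygen donors.
- Comparison on step economy: A3 needs at least as many steps as 12, and alkylation, cyclisation and ten demethylations follow, so the route would be longer.
- Equal or better: it is better on protecting-group economy at ring A (three fewer ether cleavages) and avoids the air-sensitive phenol 8. It is equal in the end game, since both plans finish with a Lewis-acid demethylation.

**Alternative 2:** Both ether C–O bonds at ring C are cut (C1–O to ring B, C6–O to ring D). Ring C becomes the cationic complex A4, [CpRu(1,2-dichloro-3,4,5-trimethoxybenzene)]PF6 (divalent ruthenium). The partners are the AB phenol 11 and the permethylated DE phenol A5. In the forward key step the phenoxide of 11 would displace the chloride at C1 and the phenoxide of A5 the chloride at C6, giving the complex A6. Photolytic decomplexation would release the tridecamethyl ether A7, which would then be demethylated.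
- In its favour: a 2 + 1 + 2 assembly; substitution on a cationic arene complex should run near room temperature; no other electrophilic aryl ether carbon is present.
- Against it: the two chlorides differ only in their neighbours (H against OMe), so the order of substitution rests on a modest steric bias. The first aryloxy group deactivates the complex just when the more hindered chloride must react. Ruthenium is stoichiometric and a decomplexation step is added. The arene ligand of A4, with two adjacent chlorines beside three methoxy groups, is not the expected product of direct halogenation of the parent trimethoxyarene. A5 needs a ring D with three differentiated oxygens made by copper coupling.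
- Comparison on structure: the C4 oxygens of rings C, D and E must be carried as methoxy groups in every fragment, so they play no role in the assembly.
- Comparison on mechanism: metal activation replaces formyl activation, and thirteen instead of ten methyl ethers must be cleaved.
- Comparison on step economy: the fragment syntheses and the decomplexation outweigh the shorter final sequence.
- Equal or better: the alternative is better on convergence and on the mildness of the ether-forming step, where ether exchange should not arise. It is equal in needing no stereocontrol.

**Alternative 3:** Ring C is opened at its C2–C3 bond and traced back to the cyclobutenone A8, a 4-aryloxy-4-(1-aryloxyvinyl)-2,3-dimethoxycyclobutenone that would derive from dimethyl squarate A10. In the forward key step, heating A8 would cause a four-electron electrocyclic ring opening to a dienylketene with the vinyl group rotating inward. A six-electron electrocyclisation would form the C2–C3 bond, and tautomerisation would give A9, with a free hydroxyl at C3 of ring C.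
- In its favour: ring C is built de novo with all five oxygens fixed by connectivity; the step is thermal, neutral and reagent-free; the AB and DE halves are joined as the ring forms.
- Against it: A8 needs a quaternary carbon bearing both a tertiary alkyl aryl ether to an electron-rich phenol and a 1-aryloxyvinyl group. Addition of a vinyl metal to a squaric ester gives a 4-hydroxy compound, and O-arylation of that tertiary alcohol by an unactivated arene has no dependable method. The alpha-metalated aryl vinyl ether of the AB unit would have to be formed in the presence of many methoxy-directed ortho positions. A9 then needs twelve demethylations.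
- Comparison on structure: it solves ring C only and treats rings D and E as purchased oxygenation patterns.
- Comparison on mechanism: the pericyclic cascade itself is well founded, but it is fed by a precursor whose synthesis is the real problem.
- Comparison on step economy: it is clearly longer.
- Equal or better: it is better on regiocontrol of the ring C oxygens and on the mildness of the key step itself. It is equal on convergence of the final union.

Key step: step 9

## Route

**Step 1**
Reactants: 1 4-fluoro-2,6-dimethoxybenzaldehyde
Product: 2 4-fluoro-2-hydroxy-6-methoxybenzaldehyde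
Conditions: BCl3 (1.1 equiv), CH2Cl2, −78 °C to 0 °C; aq. HCl
Reagents that add atoms: none
Why: Chelation-controlled ether cleavage: BCl3 bridges the formyl oxygen and one ortho methoxy oxygen, and chloride attacks that methyl group; the two ortho groups are equivalent, and the boron chelate formed together with the limited amount of reagent should hold the reaction at mono-demethylation.

**Step 2**
Reactants: 2 4-fluoro-2-hydroxy-6-methoxybenzaldehyde; 1 4-fluoro-2,6-dimethoxybenzaldehyde (3 equiv)
Product: 3 4-fluoro-2-(4-formyl-3,5-dimethoxyphenoxy)-6-methoxybenzaldehyde
Conditions: K2CO3, DMF, 100 °C, argon, slow addition of 2; excess 1 recovered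
Reagents that add atoms: none
Why: Nucleophilic aromatic substitution (addition–elimination) of the fluoride para to the formyl group of 1 by the phenoxide of 2; the fluoride of 2 is switched off while its ortho oxygen is anionic because the formyl group is then part of a vinylogous carboxylate, and the excess of 1 should keep the newly activated fluoride of 3 from competing.

**Step 3**
Reactants: 1 4-fluoro-2,6-dimethoxybenzaldehyde
Product: 4 3-bromo-4-fluoro-2,6-dimethoxybenzaldehyde
Conditions: NBS (1.05 equiv), MeCN, rt to 50 °C
Reagents that add atoms: N-bromosuccinimide, O=C1CCC(=O)N1Br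
Why: Electrophilic aromatic bromination; C3 and C5 are equivalent, each ortho to one methoxy group, para to the other, ortho to fluorine and meta to the formyl group, so all directing effects converge and one equivalent of reagent should stop at the monobromide.

**Step 4**
Reactants: 4 3-bromo-4-fluoro-2,6-dimethoxybenzaldehyde
Product: 6 4-fluoro-3-hydroxy-2,6-dimethoxybenzaldehyde, via aryl pinacol boronate 5 (not isolated)
Conditions: B2pin2, PdCl2(dppf) (5 mol %), KOAc, 1,4-dioxane, 90 °C; then NMO (excess), 50 °C; aq. NH4Cl
Reagents that add atoms: N-methylmorpholine N-oxide, C[N+]1([O-])CCOCC1 (supplies the phenol oxygen); bis(pinacolato)diboron, CC1(C)OB(OC1(C)C)B1OC(C)(C)C(C)(C)O1 (supplies the boron of 5 only)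
Why: Miyaura borylation of the aryl bromide, which tolerates the aldehyde and the aryl fluoride, followed by ipso-hydroxylation of the boronate with an amine N-oxide, in which the aryl group migrates from boron to oxygen; the N-oxide leaves the formyl group alone, whereas peroxide oxidants would risk a premature Dakin reaction.

**Step 5**
Reactants: 6 4-fluoro-3-hydroxy-2,6-dimethoxybenzaldehyde; 3 4-fluoro-2-(4-formyl-3,5-dimethoxyphenoxy)-6-methoxybenzaldehyde
Product: 7 4-fluoro-3-[4-formyl-3-(4-formyl-3,5-dimethoxyphenoxy)-5-methoxyphenoxy]-2,6-dimethoxybenzaldehyde
Conditions: Cs2CO3, DMSO, 90 °C, argon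
Reagents that add atoms: none
Why: Nucleophilic aromatic substitution of the unhindered ring D fluoride of 3 (para to formyl) by the phenoxide of 6; the anionic oxygen of 6 is ortho to its own C–F carbon and deactivates it, so 6 should not self-condense, and the fluoride of 7 has an aryloxy neighbour and should be less reactive than that of 3.

**Step 6**
Reactants: 8 2,4,6-trimethoxyphenol; 1 4-fluoro-2,6-dimethoxybenzaldehyde (1.2 equiv)
Product: 9 2,6-dimethoxy-4-(2,4,6-trimethoxyphenoxy)benzaldehyde
Conditions: K2CO3, DMF, 100 °C, argon
Reagents that add atoms: none
Why: Nucleophilic aromatic substitution of the para-formyl-activated fluoride by an electron-rich, doubly ortho-substituted phenoxide; the product carries no further leaving group, and the inert atmosphere protects the oxidisable phenoxide of 8.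

**Step 7**
Reactants: 9 2,6-dimethoxy-4-(2,4,6-trimethoxyphenoxy)benzaldehyde
Product: 11 2,6-dimethoxy-4-(2,4,6-trimethoxyphenoxy)phenol, via aryl formate 10 (not isolated)
Conditions: mCPBA (1.3 equiv), NaHCO3, CH2Cl2, 0 °C to rt; aq. Na2S2O3; then K2CO3 (cat.), degassed MeOH, rt
Reagents that add atoms: meta-chloroperoxybenzoic acid, OOC(=O)c1cccc(Cl)c1
Why: Baeyer–Villiger oxidation of an electron-rich benzaldehyde with a Dakin-type outcome: the aryl group, carrying two ortho methoxy groups and a para aryloxy group, migrates in the Criegee adduct in preference to hydride; the formate is methanolysed only after the peracid has been destroyed, so the phenol is never exposed to oxidant.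

**Step 8**
Reactants: 11 2,6-dimethoxy-4-(2,4,6-trimethoxyphenoxy)phenol (1.3 equiv); 7 4-fluoro-3-[4-formyl-3-(4-formyl-3,5-dimethoxyphenoxy)-5-methoxyphenoxy]-2,6-dimethoxybenzaldehyde
Product: 12 4-[2,6-dimethoxy-4-(2,4,6-trimethoxyphenoxy)phenoxy]-3-[4-formyl-3-(4-formyl-3,5-dimethoxyphenoxy)-5-methoxyphenoxy]-2,6-dimethoxybenzaldehyde (pentamer decamethyl ether with formyl groups at C4 of rings C, D and E)
Conditions: Cs2CO3, DMSO, 100–110 °C, argon
Reagents that add atoms: none
Why: Nucleophilic aromatic substitution of the ring C fluoride (para to formyl) by the 2,6-dimethoxyphenoxide of 11, made as reactive as possible by the cesium counterion in DMSO; the neighbouring aryloxy oxygen is a weak donor because its lone pair is shared with the formyl-bearing ring D, and fluoride is displaced far faster than an aryloxide, so exchange at the other formyl-activated ether carbons should stay minor.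

**Step 9**
Reactants: 12 pentamer decamethyl ether with formyl groups at C4 of rings C, D and E
Product: 14 pentamer decamethyl ether bearing free C4 hydroxyls on rings C/D/E, via tris(aryl formate) 13 (not isolated)
Conditions: mCPBA (4.5 equiv), NaHCO3, CH2Cl2, 0 °C to rt; aq. Na2S2O3; then K2CO3 (cat.), degassed MeOH, 0 °C to rt; AcOH quench
Reagents that add atoms: meta-chloroperoxybenzoic acid, OOC(=O)c1cccc(Cl)c1
Why: The peracid adds to each of the three formyl carbonyls to give a Criegee adduct, and the aryl group anti to the O–O bond migrates from the formyl carbon to oxygen as meta-chlorobenzoate leaves, giving an aryl formate at C4 of rings C, D and E. The closest known reaction is the Baeyer–Villiger oxidation of 2,6-dialkoxybenzaldehydes to aryl formates, the peracid form of the Dakin oxidation, here run three times in one molecule and already rehearsed in step 7. No ring is closed and no stereocentre is formed; three C4–O bonds are made and each formyl carbon leaves as formate. The selectivity needed is aryl over hydride migration at all three sites; it is secured by the substrate, because each migrating ring carries two ortho oxygen donors and a para ether oxygen that stabilise the electron-deficient migrating carbon, whereas hydride migration dominates only for electron-poor aldehydes. The second requirement is that rings A and B and the new phenols are not oxidised; the low temperature and the buffer keep the products as formates until thiosulfate has destroyed the peracid. Catalytic carbonate in degassed methanol then transfers the three formyl groups to methanol and frees the three C4 hydroxyls of 14. The same formyl groups served earlier as activators for fluoride displacement, so nothing has to be added or removed for this step.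

**Step 10**
Reactants: 14 pentamer decamethyl ether bearing free C4 hydroxyls on rings C, D and E
Product: 15 5-[2,6-dihydroxy-4-(2,4,6-trihydroxyphenoxy)phenoxy]-4-[3,4-dihydroxy-5-(3,4,5-trihydroxyphenoxy)phenoxy]benzene-1,2,3-triol (target)
Conditions: BBr3 (30 equiv), CH2Cl2, −78 °C to rt, argon; degassed MeOH then H2O, 0 °C; Sephadex LH-20, degassed acidified MeOH
Reagents that add atoms: none
Why: Lewis-acid cleavage of aryl methyl ethers: BBr3 coordinates each methoxy oxygen and bromide attacks the methyl carbon; the diaryl ether C–O bonds offer no sp3 carbon for attack and should survive, and oxygen-free hydrolytic work-up releases the thirteen hydroxyls from their borates.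

## Compound list

1 | 4-fluoro-2,6-dimethoxybenzaldehyde | COc1cc(F)cc(OC)c1C=O | starting material
2 | 4-fluoro-2-hydroxy-6-methoxybenzaldehyde | COc1cc(F)cc(O)c1C=O | intermediate
3 | 4-fluoro-2-(4-formyl-3,5-dimethoxyphenoxy)-6-methoxybenzaldehyde | COc1cc(F)cc(Oc2cc(OC)c(C=O)c(OC)c2)c1C=O | intermediate
4 | 3-bromo-4-fluoro-2,6-dimethoxybenzaldehyde | COc1cc(F)c(Br)c(OC)c1C=O | intermediate
5 | 4-fluoro-2,6-dimethoxy-3-(4,4,5,5-tetramethyl-1,3,2-dioxaborolan-2-yl)benzaldehyde | COc1cc(F)c(B2OC(C)(C)C(C)(C)O2)c(OC)c1C=O | intermediate (not isolated)
6 | 4-fluoro-3-hydroxy-2,6-dimethoxybenzaldehyde | COc1cc(F)c(O)c(OC)c1C=O | intermediate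
7 | 4-fluoro-3-[4-formyl-3-(4-formyl-3,5-dimethoxyphenoxy)-5-methoxyphenoxy]-2,6-dimethoxybenzaldehyde | COc1cc(F)c(Oc2cc(OC)c(C=O)c(Oc3cc(OC)c(C=O)c(OC)c3)c2)c(OC)c1C=O | intermediate
8 | 2,4,6-trimethoxyphenol | COc1cc(OC)c(O)c(OC)c1 | starting material
9 | 2,6-dimethoxy-4-(2,4,6-trimethoxyphenoxy)benzaldehyde | COc1cc(OC)c(Oc2cc(OC)c(C=O)c(OC)c2)c(OC)c1 | intermediate
10 | 2,6-dimethoxy-4-(2,4,6-trimethoxyphenoxy)phenyl formate | COc1cc(OC)c(Oc2cc(OC)c(OC=O)c(OC)c2)c(OC)c1 | intermediate (not isolated)
11 | 2,6-dimethoxy-4-(2,4,6-trimethoxyphenoxy)phenol | COc1cc(OC)c(Oc2cc(OC)c(O)c(OC)c2)c(OC)c1 | intermediate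
12 | 4-[2,6-dimethoxy-4-(2,4,6-trimethoxyphenoxy)phenoxy]-3-[4-formyl-3-(4-formyl-3,5-dimethoxyphenoxy)-5-methoxyphenoxy]-2,6-dimethoxybenzaldehyde | COc1cc(OC)c(Oc2cc(OC)c(Oc3cc(OC)c(C=O)c(OC)c3Oc3cc(OC)c(C=O)c(Oc4cc(OC)c(C=O)c(OC)c4)c3)c(OC)c2)c(OC)c1 | intermediate
13 | tris(formate ester) of 14 at the C4 oxygens of rings C, D and E | COc1cc(OC)c(Oc2cc(OC)c(Oc3cc(OC)c(OC=O)c(OC)c3Oc3cc(OC)c(OC=O)c(Oc4cc(OC)c(OC=O)c(OC)c4)c3)c(OC)c2)c(OC)c1 | intermediate (not isolated)
14 | 4-[2,6-dimethoxy-4-(2,4,6-trimethoxyphenoxy)phenoxy]-3-[4-hydroxy-3-(4-hydroxy-3,5-dimethoxyphenoxy)-5-methoxyphenoxy]-2,6-dimethoxyphenol | COc1cc(OC)c(Oc2cc(OC)c(Oc3cc(OC)c(O)c(OC)c3Oc3cc(OC)c(O)c(Oc4cc(OC)c(O)c(OC)c4)c3)c(OC)c2)c(OC)c1 | intermediate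
15 | 5-[2,6-dihydroxy-4-(2,4,6-trihydroxyphenoxy)phenoxy]-4-[3,4-dihydroxy-5-(3,4,5-trihydroxyphenoxy)phenoxy]benzene-1,2,3-triol | Oc1cc(O)c(Oc2cc(O)c(Oc3cc(O)c(O)c(O)c3Oc3cc(O)c(O)c(Oc4cc(O)c(O)c(O)c4)c3)c(O)c2)c(O)c1 | target

## Step count and least certain steps

Total: 10 steps. Longest linear sequence: 6 steps (1 to 4 to 6 to 7 to 12 to 14 to 15; the branch through 2 and 3 is equally long, and the branch through 9 and 11 is one step shorter).

**Step 9 (key step).** The most likely failure is premature loss of the formyl esters in the acidic, moist peracid medium. The freed 4-aryloxyphenol units would then meet the oxidant and suffer oxidative cleavage of the diaryl ethers. Hydride migration at ring D, whose ortho donors include a weaker aryloxy group, and incomplete reaction at the third site are further risks. Fallback, setting out from 12 and returning at 14: MeMgBr in THF should add to the three formyl groups to give the tris(1-hydroxyethyl) pentamer F1 (mixture of diastereomers, of no consequence). Oxidation with MnO2 or Dess–Martin periodinane should give the triacetyl pentamer F2. Baeyer–Villiger oxidation of the three aryl methyl ketones with mCPBA and a trace of CF3CO2H should give the tris(aryl acetate) F3. Here aryl competes only with methyl migration, and the acetates are far more robust toward the medium than formates. Methanolysis with K2CO3 in degassed MeOH returns 14.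

**Step 8.** Slow substitution at the crowded ring C carbon may allow the phenoxide of 11 to attack the two other formyl-activated ether carbons of 7, scrambling the oligomer by ether exchange. Fallback, setting out from 6 and returning at 12: allylation (allyl bromide, K2CO3, acetone) gives 4-fluoro-2,6-dimethoxy-3-(prop-2-en-1-yloxy)benzaldehyde F4. Its fluoride is the only electrophilic site when 11 is coupled to it (Cs2CO3, DMSO), giving the ABC allyl ether 4-[2,6-dimethoxy-4-(2,4,6-trimethoxyphenoxy)phenoxy]-2,6-dimethoxy-3-(prop-2-en-1-yloxy)benzaldehyde F5. Deallylation with Pd(PPh3)4 (zerovalent palladium) and morpholine gives the ABC phenol 4-[2,6-dimethoxy-4-(2,4,6-trimethoxyphenoxy)phenoxy]-3-hydroxy-2,6-dimethoxybenzaldehyde F6. Its phenoxide then displaces the unhindered fluoride of 3 to give 12. Compound 7 is bypassed at the cost of two extra steps.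

**Step 2.** The fluoride of 3 is about as electrophilic as that of 1, so over-reaction to oligomers can compete, and the hydrogen-bonded salicylaldehyde-type phenoxide is a modest nucleophile. Fallback, setting out from 2 and returning at 3: copper-mediated oxidative coupling (Chan–Lam) of 2 with (4-formyl-3,5-dimethoxyphenyl)boronic acid F7, using Cu(OAc)2 (divalent copper), pyridine, 4 Å molecular sieves, CH2Cl2, air, rt. No strong nucleophile is present, so the aryl fluoride of 3 cannot react further. F7 is expected to be purchasable or available by one borylation of the corresponding aryl bromide.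

**Step 4.** The bromide sits between fluorine and methoxy, so hydrodebromination or protodeboronation at this doubly ortho-substituted position can erode the borylation, and any residual boron species complicates the oxidation. Fallback, setting out from 4 and returning at 6: acetalisation (HC(OMe)3, TsOH, MeOH) gives 2-bromo-1-fluoro-4-(dimethoxymethyl)-3,5-dimethoxybenzene F8. Bromine–lithium exchange (n-BuLi, THF, −78 °C, kept cold to avoid aryne formation), trapping with B(OMe)3 and oxidation with alkaline H2O2 give 3-(dimethoxymethyl)-6-fluoro-2,4-dimethoxyphenol F9; the acetal shields the aldehyde from the peroxide. Aqueous HCl in THF then returns 6.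

**Step 10.** Ten ether cleavages may stop short at the most hindered methoxy groups, and the free polyphenol may oxidise during work-up and chromatography. Fallback, setting out from 14 and returning at 15: the crude demethylation mixture is acetylated directly (Ac2O, pyridine) to the tridecaacetate of the target F10. This is air-stable and can be separated on silica from incompletely demethylated material. Acidic methanolysis (AcCl in degassed MeOH, generating HCl) under argon then releases 15 without exposing it to base.

## Further compounds

F1 | step 9 | pentamer decamethyl ether with 1-hydroxyethyl groups at C4 of rings C, D and E (mixture of diastereomers) | COc1cc(OC)c(Oc2cc(OC)c(Oc3cc(OC)c(C(C)O)c(OC)c3Oc3cc(OC)c(C(C)O)c(Oc4cc(OC)c(C(C)O)c(OC)c4)c3)c(OC)c2)c(OC)c1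
F2 | step 9 | pentamer decamethyl ether with acetyl groups at C4 of rings C, D and E | COc1cc(OC)c(Oc2cc(OC)c(Oc3cc(OC)c(C(C)=O)c(OC)c3Oc3cc(OC)c(C(C)=O)c(Oc4cc(OC)c(C(C)=O)c(OC)c4)c3)c(OC)c2)c(OC)c1
F3 | step 9 | tris(acetate ester) of 14 at the C4 oxygens of rings C, D and E | COc1cc(OC)c(Oc2cc(OC)c(Oc3cc(OC)c(OC(C)=O)c(OC)c3Oc3cc(OC)c(OC(C)=O)c(Oc4cc(OC)c(OC(C)=O)c(OC)c4)c3)c(OC)c2)c(OC)c1
F4 | step 8 | 4-fluoro-2,6-dimethoxy-3-(prop-2-en-1-yloxy)benzaldehyde | COc1cc(F)c(OCC=C)c(OC)c1C=O
F5 | step 8 | 4-[2,6-dimethoxy-4-(2,4,6-trimethoxyphenoxy)phenoxy]-2,6-dimethoxy-3-(prop-2-en-1-yloxy)benzaldehyde | COc1cc(OC)c(Oc2cc(OC)c(Oc3cc(OC)c(C=O)c(OC)c3OCC=C)c(OC)c2)c(OC)c1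
F6 | step 8 | 4-[2,6-dimethoxy-4-(2,4,6-trimethoxyphenoxy)phenoxy]-3-hydroxy-2,6-dimethoxybenzaldehyde | COc1cc(OC)c(Oc2cc(OC)c(Oc3cc(OC)c(C=O)c(OC)c3O)c(OC)c2)c(OC)c1
F7 | step 2 | (4-formyl-3,5-dimethoxyphenyl)boronic acid | COc1cc(B(O)O)cc(OC)c1C=O
F8 | step 4 | 2-bromo-1-fluoro-4-(dimethoxymethyl)-3,5-dimethoxybenzene | COc1cc(F)c(Br)c(OC)c1C(OC)OC
F9 | step 4 | 3-(dimethoxymethyl)-6-fluoro-2,4-dimethoxyphenol | COc1cc(F)c(O)c(OC)c1C(OC)OC
F10 | step 10 | tridecaacetate of the target | CC(=O)Oc1cc(OC(C)=O)c(Oc2cc(OC(C)=O)c(Oc3cc(OC(C)=O)c(OC(C)=O)c(OC(C)=O)c3Oc3cc(OC(C)=O)c(OC(C)=O)c(Oc4cc(OC(C)=O)c(OC(C)=O)c(OC(C)=O)c4)c3)c(OC(C)=O)c2)c(OC(C)=O)c1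
A1 | alternative 1 | pentamer with free ring A triol and rings B to E as methyl ethers | Oc1cc(O)c(Oc2cc(OC)c(Oc3cc(OC)c(OC)c(OC)c3Oc3cc(OC)c(OC)c(Oc4cc(OC)c(OC)c(OC)c4)c3)c(OC)c2)c(O)c1
A2 | alternative 1 | methyl 4-aryloxy-3,5-dioxohexanoate carrying the ring B to E tetramer (racemic, enolisable) | COC(=O)CC(=O)C(Oc1cc(OC)c(Oc2cc(OC)c(OC)c(OC)c2Oc2cc(OC)c(OC)c(Oc3cc(OC)c(OC)c(OC)c3)c2)c(OC)c1)C(C)=O
A3 | alternative 1 | ring B to E tetramer phenol, decamethyl ether | Oc1cc(OC)c(Oc2cc(OC)c(OC)c(OC)c2Oc2cc(OC)c(OC)c(Oc3cc(OC)c(OC)c(OC)c3)c2)c(OC)c1
A4 | alternative 2 | [CpRu(1,2-dichloro-3,4,5-trimethoxybenzene)]PF6, written as separated components | COc1cc(Cl)c(Cl)c(OC)c1OC.[Ru+2].[cH-]1cccc1.F[P-](F)(F)(F)(F)F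
A5 | alternative 2 | 3,4-dimethoxy-5-(3,4,5-trimethoxyphenoxy)phenol | COc1cc(Oc2cc(O)cc(OC)c2OC)cc(OC)c1OC
A6 | alternative 2 | CpRu hexafluorophosphate complex (ring C bound) of the pentamer tridecamethyl ether, written as separated components | COc1cc(OC)c(Oc2cc(OC)c(Oc3cc(OC)c(OC)c(OC)c3Oc3cc(OC)c(OC)c(Oc4cc(OC)c(OC)c(OC)c4)c3)c(OC)c2)c(OC)c1.[Ru+2].[cH-]1cccc1.F[P-](F)(F)(F)(F)F
A7 | alternative 2 | pentamer tridecamethyl ether | COc1cc(OC)c(Oc2cc(OC)c(Oc3cc(OC)c(OC)c(OC)c3Oc3cc(OC)c(OC)c(Oc4cc(OC)c(OC)c(OC)c4)c3)c(OC)c2)c(OC)c1
A8 | alternative 3 | 4-(DE-aryloxy)-4-[1-(AB-aryloxy)vinyl]-2,3-dimethoxycyclobut-2-en-1-one (racemic) | COC1=C(OC)C(Oc2cc(OC)c(OC)c(Oc3cc(OC)c(OC)c(OC)c3)c2)(C(=C)Oc2c(OC)cc(Oc3c(OC)cc(OC)cc3OC)cc2OC)C1=O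
A9 | alternative 3 | pentamer dodecamethyl ether with free C3 hydroxyl on ring C | COc1cc(OC)c(Oc2cc(OC)c(Oc3cc(O)c(OC)c(OC)c3Oc3cc(OC)c(OC)c(Oc4cc(OC)c(OC)c(OC)c4)c3)c(OC)c2)c(OC)c1
A10 | alternative 3 | dimethyl squarate | COC1=C(OC)C(=O)C1=O
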